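**Plan**

- Numbering: C1 is the CH2 on ring A (4-hydroxy-3-methoxyphenyl), C3 the carbonyl carbon, C5 the carbinol carbon (R by CIP analysis of the target), C7 the CH2 on ring B (3,4-dihydroxy-5-methoxyphenyl).
- Enabling feature: the C3 carbonyl and the C5 hydroxyl are 1,3-related, so a C2≡C3 alkyne is homopropargylic to the C5 oxygen. A silicon atom carried on that oxygen can reach C3 only, through a five-membered O–Si–C3–C4–C5 ring (a 1,2-oxasilolane).
- Cuts: the C3 carbonyl is traced back to the C2≡C3 alkyne; the chain is then cut at C3–C4 (acetylide + epoxide), C1–C2 (benzylic bromide + ethynyl Grignard reagent) and C6–C7 (benzylic Grignard reagent + epichlorohydrin).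
- Forward: ring B aldehyde → benzylic chloride → C4–C7 epoxide; ring A aldehyde → C1–C3 arylpropyne; union at C3–C4; O-silylation; closure of the oxasilolane (the only ring made); oxidative removal of silicon; hydrogenolysis of three benzyl ethers.
- Stereochemistry: C5 is the carbinol carbon of (R)-epichlorohydrin; no bond to it is made or broken afterwards.

Key step: step 12

**Route**

Step 1
Reactants: 1 3,4-dihydroxy-5-methoxybenzaldehyde
Product: 2 3,4-bis(benzyloxy)-5-methoxybenzaldehyde
Conditions: BnBr (2.4 equiv), K2CO3 (3 equiv), DMF, 60 °C, N2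
Reagents that add atoms: benzyl bromide, BrCc1ccccc1
Why: Williamson etherification of both catechol phenoxides masks the oxidation-prone catechol as benzyl ethers, which tolerate the organometallic, Lewis-acid, platinum and peroxide steps and are removed together by hydrogenolysis at the end.

Step 2
Reactants: 2 3,4-bis(benzyloxy)-5-methoxybenzaldehyde
Product: 3 [3,4-bis(benzyloxy)-5-methoxyphenyl]methanol
Conditions: NaBH4, MeOH/THF, 0 °C
Reagents that add atoms: none
Why: Borohydride reduction of an aryl aldehyde to the benzylic alcohol, with the aryl benzyl and methyl ethers inert.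

Step 3
Reactants: 3 [3,4-bis(benzyloxy)-5-methoxyphenyl]methanol
Product: 4 1,2-bis(benzyloxy)-5-(chloromethyl)-3-methoxybenzene
Conditions: SOCl2 (1.2 equiv), CH2Cl2, 0 °C → rt
Reagents that add atoms: thionyl chloride, O=S(Cl)Cl
Why: Chlorodehydroxylation of an electron-rich benzylic alcohol through its chlorosulfite is fast at 0 °C, and the chloride is preferred over the bromide because it couples less with itself during Grignard formation.

Step 4
Reactants: 4 1,2-bis(benzyloxy)-5-(chloromethyl)-3-methoxybenzene, 5 (R)-epichlorohydrin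
Product: 7 (2R)-4-[3,4-bis(benzyloxy)-5-methoxyphenyl]-1-chlorobutan-2-ol, via ring B benzylmagnesium chloride 6 (not isolated)
Conditions: Mg turnings (3 equiv), THF, 0 °C, slow addition of 4 at high dilution; then CuI (10 mol%), 5 (0.8 equiv), −40 → 0 °C
Reagents that add atoms: none
Why: Grignard formation followed by CuI-catalysed SN2 opening of the epoxide at its unsubstituted carbon (faster at low temperature than displacement of the primary chloride) forms C6–C7, and since the carbinol carbon of 5 is not touched its configuration becomes that of C5, giving the (R)-chlorohydrin.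

Step 5
Reactants: 7 (2R)-4-[3,4-bis(benzyloxy)-5-methoxyphenyl]-1-chlorobutan-2-ol
Product: 8 (2R)-2-{2-[3,4-bis(benzyloxy)-5-methoxyphenyl]ethyl}oxirane
Conditions: K2CO3 (2 equiv), MeOH, rt
Reagents that add atoms: none
Why: Intramolecular Williamson reaction (3-exo-tet) of the chlorohydrin alkoxide displaces chloride at the primary carbon, so the oxygen-bearing stereocentre keeps its configuration and the (R)-epoxide results.

Step 6
Reactants: 9 vanillin
Product: 10 4-(benzyloxy)-3-methoxybenzaldehyde
Conditions: BnBr (1.2 equiv), K2CO3 (1.5 equiv), DMF, 60 °C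
Reagents that add atoms: benzyl bromide, BrCc1ccccc1
Why: Williamson etherification of the single phenol gives the same protecting group as on ring B, so that one hydrogenolysis frees all three phenols.

Step 7
Reactants: 10 4-(benzyloxy)-3-methoxybenzaldehyde
Product: 11 [4-(benzyloxy)-3-methoxyphenyl]methanol
Conditions: NaBH4, MeOH/THF, 0 °C
Reagents that add atoms: none
Why: Borohydride reduction of the aryl aldehyde to the benzylic alcohol.

Step 8
Reactants: 11 [4-(benzyloxy)-3-methoxyphenyl]methanol
Product: 12 1-(benzyloxy)-4-(bromomethyl)-2-methoxybenzene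
Conditions: PBr3 (0.4 equiv), Et2O, 0 °C; used at once
Reagents that add atoms: phosphorus tribromide, BrP(Br)Br
Why: Bromodehydroxylation of a benzylic alcohol with PBr3 gives the reactive p-alkoxybenzylic bromide needed as the electrophile of the next step.

Step 9
Reactants: 12 1-(benzyloxy)-4-(bromomethyl)-2-methoxybenzene, 13 ethynylmagnesium bromide
Product: 14 1-(benzyloxy)-2-methoxy-4-(prop-2-yn-1-yl)benzene
Conditions: 13 (0.5 M in THF, 2.5 equiv), CuCl (10 mol%), THF, 0 → 50 °C, slow addition of 12
Reagents that add atoms: none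
Why: Copper-catalysed cross-coupling of an alkynyl Grignard reagent with a benzylic bromide forms C1–C2, and the excess of 13 with slow addition of 12 should suppress a second benzylation of the product alkyne.

Step 10
Reactants: 14 1-(benzyloxy)-2-methoxy-4-(prop-2-yn-1-yl)benzene, 8 (2R)-2-{2-[3,4-bis(benzyloxy)-5-methoxyphenyl]ethyl}oxirane
Product: 16 (3R)-7-[4-(benzyloxy)-3-methoxyphenyl]-1-[3,4-bis(benzyloxy)-5-methoxyphenyl]hept-5-yn-3-ol, via ring A propynyllithium 15 (not isolated)
Conditions: 14 (1.5 equiv), n-BuLi (1.45 equiv), THF, −78 °C; BF3·OEt2 (1.5 equiv), −78 °C; then 8 (1.0 equiv), −78 °C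
Reagents that add atoms: none
Why: Yamaguchi–Hirao alkynylation, in which the lithium acetylide with BF3·OEt2 opens the epoxide at its CH2 terminus at −78 °C and forms C3–C4, leaves the C5–O bond alone so that (R) is retained, while kinetic deprotonation of the sp C–H with slightly less than one equivalent of base avoids metalation of the C1 methylene.

Step 11
Reactants: 16 (3R)-7-[4-(benzyloxy)-3-methoxyphenyl]-1-[3,4-bis(benzyloxy)-5-methoxyphenyl]hept-5-yn-3-ol, 17 1,1,3,3-tetramethyldisilazane
Product: 18 {[(3R)-7-[4-(benzyloxy)-3-methoxyphenyl]-1-[3,4-bis(benzyloxy)-5-methoxyphenyl]hept-5-yn-3-yl]oxy}dimethylsilane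
Conditions: 17 (1.5 equiv), neat or minimal hexane, 50 °C; volatiles removed in vacuo; crude product used directly
Reagents that add atoms: none
Why: Transsilylation of the secondary alcohol by the disilazane gives the hydrodimethylsilyl ether with ammonia as the only by-product, so no base or chloride that could disturb the platinum catalyst is carried into the next step.

Step 12
Reactants: 18 {[(3R)-7-[4-(benzyloxy)-3-methoxyphenyl]-1-[3,4-bis(benzyloxy)-5-methoxyphenyl]hept-5-yn-3-yl]oxy}dimethylsilane
Product: 19 (3E,5R)-3-{2-[4-(benzyloxy)-3-methoxyphenyl]ethylidene}-5-{2-[3,4-bis(benzyloxy)-5-methoxyphenyl]ethyl}-2,2-dimethyl-1,2-oxasilolane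
Conditions: H2PtCl6·6H2O (0.5 mol%, THF stock solution), CH2Cl2 (0.05 M), rt, Ar; concentrated and used crude
Reagents that add atoms: none
Why: The hydrosilane reduces H2PtCl6 to zerovalent platinum, which adds oxidatively into the Si–H bond of 18; the C2≡C3 alkyne then inserts so that silicon and hydrogen arrive on the same face (a Chalk–Harrod-type cycle), and reductive elimination leaves C3–Si and C2–H. The closest known reaction type is the platinum-catalysed intramolecular hydrosilylation of homopropargylic hydrodimethylsilyl ethers to 3-alkylidene-1,2-oxasilolanes, of which this is a direct application. The one ring formed, O–Si–C3–C4–C5, closes in the 5-exo-dig mode. No stereocentre is created: C5 is a spectator, and the E geometry of the alkylidene follows from syn addition and is lost in step 13. The selectivity required is C3 over C2, two alkyne carbons that are both flanked by CH2 groups and electronically alike, and the two-atom O–Si tether from C5 secures it, because delivery to C2 would need a six-membered ring with an endocyclic double bond having Si and C4 cis, which a syn addition cannot produce. Dilution to about 0.05 M should keep the intramolecular path ahead of intermolecular hydrosilylation.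

Step 13
Reactants: 19 (3E,5R)-3-{2-[4-(benzyloxy)-3-methoxyphenyl]ethylidene}-5-{2-[3,4-bis(benzyloxy)-5-methoxyphenyl]ethyl}-2,2-dimethyl-1,2-oxasilolane
Product: 20 (5R)-1-[4-(benzyloxy)-3-methoxyphenyl]-7-[3,4-bis(benzyloxy)-5-methoxyphenyl]-5-hydroxyheptan-3-one
Conditions: 30% aq. H2O2 (excess), KF, KHCO3, THF/MeOH 1:1, rt
Reagents that add atoms: hydrogen peroxide, OO
Why: Tamao–Fleming oxidation, in which fluoride-assisted attack of hydroperoxide on the alkoxy-activated silicon is followed by a 1,2-shift of the alkenyl carbon from silicon to oxygen and hydrolysis of both Si–O bonds, delivers the C3 carbonyl and the free C5 hydroxyl in a bicarbonate-buffered medium mild enough for a β-hydroxy ketone.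

Step 14
Reactants: 20 (5R)-1-[4-(benzyloxy)-3-methoxyphenyl]-7-[3,4-bis(benzyloxy)-5-methoxyphenyl]-5-hydroxyheptan-3-one
Product: 21 (5R)-7-(3,4-dihydroxy-5-methoxyphenyl)-5-hydroxy-1-(4-hydroxy-3-methoxyphenyl)heptan-3-one
Conditions: H2 (1 atm), 10% Pd/C, EtOAc/EtOH, rt; filtration and concentration under Ar
Reagents that add atoms: none
Why: Catalytic hydrogenolysis cleaves the three aryl benzyl ethers, while the aliphatic ketone and the non-benzylic secondary alcohol are not reduced at one atmosphere and room temperature, so C5 stays (R).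

**Compound list**

1 | 3,4-dihydroxy-5-methoxybenzaldehyde | COc1cc(C=O)cc(O)c1O | starting material
2 | 3,4-bis(benzyloxy)-5-methoxybenzaldehyde | COc1cc(C=O)cc(OCc2ccccc2)c1OCc3ccccc3 | intermediate
3 | [3,4-bis(benzyloxy)-5-methoxyphenyl]methanol | COc1cc(CO)cc(OCc2ccccc2)c1OCc3ccccc3 | intermediate
4 | 1,2-bis(benzyloxy)-5-(chloromethyl)-3-methoxybenzene | COc1cc(CCl)cc(OCc2ccccc2)c1OCc3ccccc3 | intermediate
5 | (R)-epichlorohydrin | ClC[C@H]1CO1 | starting material
6 | [3,4-bis(benzyloxy)-5-methoxybenzyl]magnesium chloride | COc1cc(C[Mg]Cl)cc(OCc2ccccc2)c1OCc3ccccc3 | intermediate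
7 | (2R)-4-[3,4-bis(benzyloxy)-5-methoxyphenyl]-1-chlorobutan-2-ol | COc1cc(CC[C@@H](O)CCl)cc(OCc2ccccc2)c1OCc3ccccc3 | intermediate
8 | (2R)-2-{2-[3,4-bis(benzyloxy)-5-methoxyphenyl]ethyl}oxirane | COc1cc(CC[C@@H]2CO2)cc(OCc3ccccc3)c1OCc4ccccc4 | intermediate
9 | vanillin | COc1cc(C=O)ccc1O | starting material
10 | 4-(benzyloxy)-3-methoxybenzaldehyde | COc1cc(C=O)ccc1OCc2ccccc2 | intermediate
11 | [4-(benzyloxy)-3-methoxyphenyl]methanol | COc1cc(CO)ccc1OCc2ccccc2 | intermediate
12 | 1-(benzyloxy)-4-(bromomethyl)-2-methoxybenzene | COc1cc(CBr)ccc1OCc2ccccc2 | intermediate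
13 | ethynylmagnesium bromide | C#C[Mg]Br | starting material
14 | 1-(benzyloxy)-2-methoxy-4-(prop-2-yn-1-yl)benzene | COc1cc(CC#C)ccc1OCc2ccccc2 | intermediate
15 | {3-[4-(benzyloxy)-3-methoxyphenyl]prop-1-yn-1-yl}lithium | COc1cc(CC#C[Li])ccc1OCc2ccccc2 | intermediate
16 | (3R)-7-[4-(benzyloxy)-3-methoxyphenyl]-1-[3,4-bis(benzyloxy)-5-methoxyphenyl]hept-5-yn-3-ol | COc1cc(CC#CC[C@H](O)CCc2cc(OC)c(OCc3ccccc3)c(OCc4ccccc4)c2)ccc1OCc5ccccc5 | intermediate
17 | 1,1,3,3-tetramethyldisilazane | C[SiH](C)N[SiH](C)C | starting material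
18 | {[(3R)-7-[4-(benzyloxy)-3-methoxyphenyl]-1-[3,4-bis(benzyloxy)-5-methoxyphenyl]hept-5-yn-3-yl]oxy}dimethylsilane | COc1cc(CC#CC[C@H](O[SiH](C)C)CCc2cc(OC)c(OCc3ccccc3)c(OCc4ccccc4)c2)ccc1OCc5ccccc5 | intermediate
19 | (3E,5R)-3-{2-[4-(benzyloxy)-3-methoxyphenyl]ethylidene}-5-{2-[3,4-bis(benzyloxy)-5-methoxyphenyl]ethyl}-2,2-dimethyl-1,2-oxasilolane | COc1cc(C/C=C2\C[C@@H](CCc3cc(OC)c(OCc4ccccc4)c(OCc5ccccc5)c3)O[Si]2(C)C)ccc1OCc6ccccc6 | intermediate
20 | (5R)-1-[4-(benzyloxy)-3-methoxyphenyl]-7-[3,4-bis(benzyloxy)-5-methoxyphenyl]-5-hydroxyheptan-3-one | COc1cc(CCC(=O)C[C@H](O)CCc2cc(OC)c(OCc3ccccc3)c(OCc4ccccc4)c2)ccc1OCc5ccccc5 | intermediate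
21 | (5R)-7-(3,4-dihydroxy-5-methoxyphenyl)-5-hydroxy-1-(4-hydroxy-3-methoxyphenyl)heptan-3-one | COc1cc(CCC(=O)C[C@H](O)CCc2cc(O)c(O)c(OC)c2)ccc1O | target

**Step count**

Total: 14 steps. Longest linear sequence: 10 steps (steps 1–5 and 10–14, from compound 1).

**Steps most likely to fail**

Step 4. Wurtz-type homocoupling during formation of the electron-rich benzylic Grignard reagent could consume the chloride before it meets the epoxide, and any chlorohydrin alkoxide that closes to the epoxide in the flask would be alkylated a second time. The fallback sets out from 4 and comes back at 8, and uses 4 as the electrophile instead of as a nucleophile precursor. Coupling of 4 with allylmagnesium bromide (THF, 0 °C → rt) should give 4-[3,4-bis(benzyloxy)-5-methoxyphenyl]but-1-ene F1. Epoxidation with mCPBA (CH2Cl2, NaHCO3, 0 °C) should give racemic 2-{2-[3,4-bis(benzyloxy)-5-methoxyphenyl]ethyl}oxirane F2. Hydrolytic kinetic resolution with (R,R)-(salen)Co(OAc), the acetate of trivalent cobalt with (R,R)-N,N'-bis(3,5-di-tert-butylsalicylidene)-1,2-cyclohexanediamine (0.5 mol%), and H2O (0.55 equiv) in THF at rt should hydrolyse the (S)-epoxide and leave the (R)-epoxide 8. The cost is that at most half of the material can be recovered as 8; the stereocentre then comes from the catalyst and not from 5.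

Step 10. Three processes could compete with the acetylide opening: metalation at the doubly activated C1 methylene of 14 with propargyl–allenyl isomerisation, Lewis-acid-triggered Friedel–Crafts closure of the electron-rich ring B onto the activated epoxide, and BF3-induced epoxide rearrangement. The fallback sets out from 8, uses bromide 12, and comes back at 16; it needs neither a Lewis acid nor the arylpropyne 14, so it also covers a failure of step 9. Opening of 8 with lithium acetylide–ethylenediamine complex, LiC≡CH·H2NCH2CH2NH2 (DMSO/THF, rt), should give (3R)-1-[3,4-bis(benzyloxy)-5-methoxyphenyl]hex-5-yn-3-ol F3. Copper-promoted benzylation of its terminal alkyne with 12 (CuI, Cs2CO3, MeCN, rt) should then form C1–C2 last and give 16.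

Step 12. Intermolecular hydrosilylation and oligomerisation, platinum-induced migration of the new double bond towards conjugation with ring A, or hydrolysis of the Si–O tether before ring closure would erode the delivery of silicon to C3. The fallback sets out from 16 and comes back at 20, replacing the silicon tether by a carbonate oxygen tether. Acylation of 16 with Boc2O (DMAP cat., MeCN, rt) should give (3R)-7-[4-(benzyloxy)-3-methoxyphenyl]-1-[3,4-bis(benzyloxy)-5-methoxyphenyl]hept-5-yn-3-yl tert-butyl carbonate F4. With Ph3PAuNTf2 (monovalent gold, 2 mol%, CH2Cl2, rt) the carbonyl oxygen should attack C3 in a 6-exo-dig closure with loss of 2-methylpropene, giving (4Z,6R)-4-{2-[4-(benzyloxy)-3-methoxyphenyl]ethylidene}-6-{2-[3,4-bis(benzyloxy)-5-methoxyphenyl]ethyl}-1,3-dioxan-2-one F5. Mild hydrolysis of this cyclic enol carbonate (LiOH, aq. THF, 0 °C, then neutralisation) should release the C3 ketone and the C5 hydroxyl, giving 20 without passing through 18 and 19.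

**Further compounds**

F1 | step 4 | 4-[3,4-bis(benzyloxy)-5-methoxyphenyl]but-1-ene | COc1cc(CCC=C)cc(OCc2ccccc2)c1OCc3ccccc3
F2 | step 4 | racemic 2-{2-[3,4-bis(benzyloxy)-5-methoxyphenyl]ethyl}oxirane | COc1cc(CCC2CO2)cc(OCc3ccccc3)c1OCc4ccccc4
F3 | step 10 | (3R)-1-[3,4-bis(benzyloxy)-5-methoxyphenyl]hex-5-yn-3-ol | COc1cc(CC[C@@H](O)CC#C)cc(OCc2ccccc2)c1OCc3ccccc3
F4 | step 12 | (3R)-7-[4-(benzyloxy)-3-methoxyphenyl]-1-[3,4-bis(benzyloxy)-5-methoxyphenyl]hept-5-yn-3-yl tert-butyl carbonate | COc1cc(CC#CC[C@H](OC(=O)OC(C)(C)C)CCc2cc(OC)c(OCc3ccccc3)c(OCc4ccccc4)c2)ccc1OCc5ccccc5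
F5 | step 12 | (4Z,6R)-4-{2-[4-(benzyloxy)-3-methoxyphenyl]ethylidene}-6-{2-[3,4-bis(benzyloxy)-5-methoxyphenyl]ethyl}-1,3-dioxan-2-one | COc1cc(C/C=C2/C[C@@H](CCc3cc(OC)c(OCc4ccccc4)c(OCc5ccccc5)c3)OC(=O)O2)ccc1OCc6ccccc6
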